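The cyclohexane ring is cut back to a 4-substituted cyclohexenone. That ring is opened at C1'–C6' and C2'=C3' to give methyl vinyl ketone and an acetaldehyde that already carries the complete bromo-oxane ring from (R)-linalool. The feature exploited is the C1' methine. It sits α to the aldehyde carbon (future C2') and next to quaternary C6, whose O1, CH3 and C5H2 groups cannot bias it. A chiral pyrrolidine enamine therefore sets C1' while one pot builds both ring bonds. The residual enone keeps C3' and C5' distinct for a regiodefined C3'=C4' alkene. This alkene is taken to the trans-diequatorial Br/Cl pair by epoxide opening, bromonium relay and halogen interchange.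

Key step: step 4

Locants: oxane O1, C2 (CMe2), C3 (CHBr), C4, C5, C6 (quaternary). Cyclohexane C1' (on C6), C2', C3' (CHBr), C4' (CClMe), C5', C6'. "Bottom" is the ring face towards which the equatorial C1'–C6 bond tilts, so C1'–H is axial on top. The axial positions are top at C3' and bottom at C4'.
Assumption: (R)-linalool of high enantiomeric purity and both antipodes of the fructose-type ketone catalyst are taken as purchasable.

Step 1
Reactants: 1 (R)-linalool; 2 N-bromosuccinimide
Product: 3 (3S,6R)-3-bromo-6-ethenyl-2,2,6-trimethyloxane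
Conditions: NBS (1.05 equiv), CH2Cl2, 0 °C, dark; chromatography
Reagents that add atoms: N-bromosuccinimide (2), O=C1CCC(=O)N1Br
Why: Electrophilic bromoetherification, known for linalool itself, in which Br+ adds chemoselectively to the electron-rich trisubstituted alkene and the tertiary OH captures the tertiary terminus in the Markovnikov 6-endo mode; C6 is carried over from 1, whereas C3 forms without useful facial bias, so the (3S) epimer (Br and vinyl both equatorial) must be separated from the (3R) epimer and the 5-exo oxolanes.

Step 2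
Reactants: 3 (3S,6R)-3-bromo-6-ethenyl-2,2,6-trimethyloxane
Product: 5 2-[(2R,5S)-5-bromo-2,6,6-trimethyloxan-2-yl]ethan-1-ol, via B-alkyl-9-BBN adduct 4 (not isolated)
Conditions: 9-BBN, THF, 0 °C → rt; then 30% H2O2, aq NaOH, 0 °C
Reagents that add atoms: hydrogen peroxide, OO
Why: Brown hydroboration–oxidation, in which the bulky dialkylborane places boron on the terminal carbon of the only alkene and cold alkaline peroxide replaces B by OH, while the equatorial neopentyl-type bromide (no antiperiplanar H, blocked backside) is untouched and no stereocentre is formed or disturbed.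

Step 3
Reactants: 5 2-[(2R,5S)-5-bromo-2,6,6-trimethyloxan-2-yl]ethan-1-ol
Product: 6 2-[(2R,5S)-5-bromo-2,6,6-trimethyloxan-2-yl]acetaldehyde
Conditions: Dess–Martin periodinane, CH2Cl2, 0 °C → rt; short silica plug, used at once
Reagents that add atoms: none
Why: Dess–Martin oxidation stops at the aldehyde without base, which matters because 6 is a β-alkoxy aldehyde that could ring-open by retro-oxa-Michael reaction on storage or on contact with base.

Step 4
Reactants: 6 2-[(2R,5S)-5-bromo-2,6,6-trimethyloxan-2-yl]acetaldehyde; 7 methyl vinyl ketone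
Product: 9 (4R)-4-[(2R,5S)-5-bromo-2,6,6-trimethyloxan-2-yl]cyclohex-2-en-1-one, via keto aldehyde 8 (not isolated)
Conditions: (S)-2-[diphenyl(trimethylsilyloxy)methyl]pyrrolidine (20 mol %), ethyl 3,4-dihydroxybenzoate (20 mol %), 7 (1.5 equiv), CH2Cl2 (concentrated), 4 °C; excess 7 stripped in vacuo; then LiOH (0.5 equiv), i-PrOH, 0 °C → rt, pH 7 quench
Reagents that add atoms: methyl vinyl ketone (7), C=CC(C)=O
Why: Aldehyde 6 and the (S)-pyrrolidine form the E, s-trans enamine, whose face under the CPh2(OSiMe3) group is blocked, so the hydrogen-bond-activated enone 7 is attacked by Cα (= C1') from the open face, the C1'–C6' bond forms, and hydrolysis releases keto aldehyde 8 and the amine. The closest known chemistry is the amine-catalysed enantioselective Michael addition of aldehydes to vinyl ketones, followed by base-induced cyclodehydration of the resulting 2-substituted 5-oxohexanals to 4-substituted cyclohexenones. The cyclohexenone ring closes by a favoured 6-(enolendo)-exo-trig aldol addition of the methyl-side enolate carbon (C3') to the aldehyde carbon (C2'), the only closure that gives an unstrained ring, and E1cB loss of water installs C2'=C3'. C1' is the only new stereocentre and is set by the catalyst: the (S)-amine gives the arrangement that is R in 9 (formally S in 8, where CHO outranks C6), while O1, CH3 and C5H2 on C6 are too alike to compete. The step needs enamine face selectivity, which quaternary C6 helps by allowing a single enamine rotamer, and it needs the β C6–O1 bond and the C1'–H to survive, which rests on the poor tertiary-alkoxide leaving group, the weakly acidic co-catalyst, the low temperature and a brief sub-stoichiometric LiOH treatment quenched before γ-deprotonation of 9 sets in.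

Step 5
Reactants: 9 (4R)-4-[(2R,5S)-5-bromo-2,6,6-trimethyloxan-2-yl]cyclohex-2-en-1-one
Product: 11 (4R)-4-[(2R,5S)-5-bromo-2,6,6-trimethyloxan-2-yl]cyclohex-1-en-1-yl trifluoromethanesulfonate, via lithium enolate 10 (not isolated)
Conditions: LiBH(s-Bu)3 (1.05 equiv), THF, −78 °C; then PhNTf2, −78 °C → rt
Reagents that add atoms: N-phenylbis(trifluoromethanesulfonimide), O=S(=O)(N(c1ccccc1)S(=O)(=O)C(F)(F)F)C(F)(F)F
Why: Conjugate reduction of a β-unsubstituted cyclohexenone by the bulky trialkylborohydride followed by O-triflation of the enolate is a known one-flask sequence; enolate 10 lies between C3' and C4', is not conjugated to C1'–H and has no β leaving group, so C1' and the oxane survive, and the hindered secondary bromide is inert to one equivalent of hydride at −78 °C.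

Step 6
Reactants: 11 (4R)-4-[(2R,5S)-5-bromo-2,6,6-trimethyloxan-2-yl]cyclohex-1-en-1-yl trifluoromethanesulfonate
Product: 12 (3S,6R)-3-bromo-2,2,6-trimethyl-6-[(1R)-4-methylcyclohex-3-en-1-yl]oxane
Conditions: Pd(PPh3)4 (5 mol %), Me2Zn (1.5 equiv), THF, 0 °C → rt
Reagents that add atoms: dimethylzinc, C[Zn]C
Why: Negishi cross-coupling, in which zerovalent palladium inserts into the vinyl C–OTf bond far faster than into the unactivated hindered secondary C–Br bond, and methyl transfer from zinc gives the trisubstituted C3'=C4' alkene at the position fixed by the triflate.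

Step 7
Reactants: 12 (3S,6R)-3-bromo-2,2,6-trimethyl-6-[(1R)-4-methylcyclohex-3-en-1-yl]oxane
Product: 13 (1R,4R,6S)-4-[(2R,5S)-5-bromo-2,6,6-trimethyloxan-2-yl]-1-methyl-7-oxabicyclo[4.1.0]heptane (oxygen on the top face, anti to the oxanyl group)
Conditions: 1,2:4,5-di-O-isopropylidene-β-L-erythro-2,3-hexodiulo-2,6-pyranose (30 mol %), 2KHSO5·KHSO4·K2SO4, K2CO3, Bu4NHSO4 (cat.), MeCN–CH2(OMe)2–aq Na2B4O7/Na2EDTA buffer, 0 °C
Reagents that add atoms: potassium peroxymonosulfate, [K+].[O-]S(=O)(=O)OO
Why: Shi asymmetric epoxidation, chosen because the two alkene faces are sterically alike (C1' is remote), so the chiral dioxirane decides; the L-series ketone, whose sense of induction on trisubstituted cyclohexenes is opposite to that of the D-fructose ketone, should deliver oxygen to the top face and set C3' (S) and C4' (R).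

Step 8
Reactants: 13 (1R,4R,6S)-4-[(2R,5S)-5-bromo-2,6,6-trimethyloxan-2-yl]-1-methyl-7-oxabicyclo[4.1.0]heptane
Product: 14 (1S,2S,5R)-2-bromo-5-[(2R,5S)-5-bromo-2,6,6-trimethyloxan-2-yl]-2-methylcyclohexan-1-ol (C3'–OH axial on top, C4'–Br axial on the bottom)
Conditions: LiBr (5 equiv), AcOH (2 equiv), THF, 0 °C → rt
Reagents that add atoms: lithium bromide, [Li+].[Br-]
Why: Trans-diaxial (Fürst–Plattner) epoxide opening: with the oxanyl group locking the chair, the top-face oxygen can stay axial only on C3', so bromide enters C4' from the bottom face, which is also the electronically favoured tertiary site, inverting C4'; acetic acid is too weak to cleave the di-tertiary oxane ether.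

Step 9
Reactants: 14 (1S,2S,5R)-2-bromo-5-[(2R,5S)-5-bromo-2,6,6-trimethyloxan-2-yl]-2-methylcyclohexan-1-ol
Product: 15 (3S,6R)-3-bromo-6-[(1R,3S,4S)-4-bromo-3-chloro-4-methylcyclohexyl]-2,2,6-trimethyloxane (Cl axial on top at C3', Br axial on the bottom at C4')
Conditions: 1-chloro-N,N,2-trimethylprop-1-en-1-amine (1.5 equiv), CH2Cl2, 0 °C → rt
Reagents that add atoms: 1-chloro-N,N,2-trimethylprop-1-en-1-amine, CC(C)=C(Cl)N(C)C
Why: Neutral deoxychlorination by an α-chloroenamine (Ghosez reagent) with anchimeric assistance: the axial imidate leaving group on C3' is antiperiplanar to the axial C4'–Br bond and departs with bromine participation to a bottom-face bromonium ion, which chloride opens from the top, trans-diaxially at C3', to give 15 with net retention (attack at C4' would give 16 directly, which is carried along); no acid is liberated, so the oxane and the tertiary bromide are spared.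

Step 10
Reactants: 15 (3S,6R)-3-bromo-6-[(1R,3S,4S)-4-bromo-3-chloro-4-methylcyclohexyl]-2,2,6-trimethyloxane
Product: 16 deoxycaespitol, (3S,6R)-3-bromo-6-[(1R,3R,4R)-3-bromo-4-chloro-4-methylcyclohexyl]-2,2,6-trimethyloxane
Conditions: MeCN, 2,6-di-tert-butylpyridine (0.2 equiv), 80 °C, sealed tube, dark; recovered 15 resubmitted
Reagents that add atoms: none
Why: Thermal diaxial-to-diequatorial rearrangement of a vicinal dihalide (dyotropic 1,2-interchange through a tight halonium–halide pair), known for 5α,6β-dihalo steroids: each halogen migrates on its own face, so top-face Cl moves to C4' and bottom-face Br to C3', inverting both centres to (3'R,4'R); the equilibrium should favour 16 because chlorine gains the tertiary and bromine the secondary carbon and the polar solvent stabilises the gauche dihalide.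

Compound list
1 | (R)-linalool | O[C@@](C)(C=C)CCC=C(C)C | starting material
2 | N-bromosuccinimide | O=C1CCC(=O)N1Br | starting material
3 | (3S,6R)-3-bromo-6-ethenyl-2,2,6-trimethyloxane | CC1(C)O[C@@](C)(C=C)CC[C@@H]1Br | intermediate
4 | 9-{2-[(2S,5S)-5-bromo-2,6,6-trimethyloxan-2-yl]ethyl}-9-borabicyclo[3.3.1]nonane (same spatial arrangement as 3; the descriptor change is formal) | CC1(C)O[C@@](C)(CCB2C3CCCC2CCC3)CC[C@@H]1Br | intermediate
5 | 2-[(2R,5S)-5-bromo-2,6,6-trimethyloxan-2-yl]ethan-1-ol | CC1(C)O[C@@](C)(CCO)CC[C@@H]1Br | intermediate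
6 | 2-[(2R,5S)-5-bromo-2,6,6-trimethyloxan-2-yl]acetaldehyde | CC1(C)O[C@@](C)(CC=O)CC[C@@H]1Br | intermediate
7 | methyl vinyl ketone | C=CC(C)=O | starting material
8 | (2S)-2-[(2R,5S)-5-bromo-2,6,6-trimethyloxan-2-yl]-5-oxohexanal | CC1(C)O[C@@](C)([C@@H](C=O)CCC(C)=O)CC[C@@H]1Br | intermediate
9 | (4R)-4-[(2R,5S)-5-bromo-2,6,6-trimethyloxan-2-yl]cyclohex-2-en-1-one | CC1(C)O[C@@](C)([C@@H]2CCC(=O)C=C2)CC[C@@H]1Br | intermediate
10 | lithium (4R)-4-[(2R,5S)-5-bromo-2,6,6-trimethyloxan-2-yl]cyclohex-1-en-1-olate | [Li+].CC1(C)O[C@@](C)([C@@H]2CCC([O-])=CC2)CC[C@@H]1Br | intermediate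
11 | (4R)-4-[(2R,5S)-5-bromo-2,6,6-trimethyloxan-2-yl]cyclohex-1-en-1-yl trifluoromethanesulfonate | CC1(C)O[C@@](C)([C@@H]2CCC(OS(=O)(=O)C(F)(F)F)=CC2)CC[C@@H]1Br | intermediate
12 | (3S,6R)-3-bromo-2,2,6-trimethyl-6-[(1R)-4-methylcyclohex-3-en-1-yl]oxane | CC1(C)O[C@@](C)([C@@H]2CCC(C)=CC2)CC[C@@H]1Br | intermediate
13 | (1R,4R,6S)-4-[(2R,5S)-5-bromo-2,6,6-trimethyloxan-2-yl]-1-methyl-7-oxabicyclo[4.1.0]heptane | CC1(C)O[C@@](C)([C@@H]2CC[C@@]3(C)O[C@H]3C2)CC[C@@H]1Br | intermediate
14 | (1S,2S,5R)-2-bromo-5-[(2R,5S)-5-bromo-2,6,6-trimethyloxan-2-yl]-2-methylcyclohexan-1-ol | CC1(C)O[C@@](C)([C@@H]2CC[C@](C)(Br)[C@@H](O)C2)CC[C@@H]1Br | intermediate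
15 | (3S,6R)-3-bromo-6-[(1R,3S,4S)-4-bromo-3-chloro-4-methylcyclohexyl]-2,2,6-trimethyloxane | CC1(C)O[C@@](C)([C@@H]2CC[C@](C)(Br)[C@@H](Cl)C2)CC[C@@H]1Br | intermediate
16 | deoxycaespitol, (3S,6R)-3-bromo-6-[(1R,3R,4R)-3-bromo-4-chloro-4-methylcyclohexyl]-2,2,6-trimethyloxane | CC1(C)O[C@@](C)([C@@H]2CC[C@@](C)(Cl)[C@H](Br)C2)CC[C@@H]1Br | target

Total step count: 10. Longest linear sequence: 10 steps, from (R)-linalool.

Steps most likely to fail

Step 4. Three processes may interfere. The enamine may expel O1 from C6, which opens the oxane by retro-oxa-Michael reaction and leads to unselective re-closure or epoxide formation onto C3. C–C bond formation at the neopentyl-type enamine carbon may be too slow. C1' may erode through the dienolate in the base stage. The fallback replaces catalytic enamine chemistry by a stoichiometric auxiliary (Enders hydrazone alkylation). It sets out from 6. Condensation with (R)-1-amino-2-(methoxymethyl)pyrrolidine gives the (E)-RAMP hydrazone F1. Deprotonation with LDA in THF and alkylation at −100 °C with 2-(2-iodoethyl)-2-methyl-1,3-dioxolane gives the alkylated hydrazone F2. The R auxiliary directs the electrophile to the face required for C1', and lithiated hydrazones bearing β-oxygen are known to be alkylated at low temperature without β-elimination. Two-phase cleavage with aqueous oxalic acid gives the dioxolane aldehyde F3. Treatment with PPTS in wet acetone unmasks the ketone. The sequence comes back to the route at 8, which is closed to 9 with LiOH as in step 4.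

Step 10. The equilibrium may stop short of full conversion, or the tertiary bromide may lose HBr on heating, with acid damage to the oxane. The fallback drops the relay through 13–15 and sets out from 12. It uses direct anti addition of BrCl (NBS, Et4NCl, CH2Cl2, −78 °C → 0 °C), a known Markovnikov interhalogen addition. The bottom-face bromonium ion opened by chloride at C4' gives 16. The top-face bromonium ion gives the trans-diaxial diastereomer F4, whose formation is stereoelectronically favoured. The two are separated by chromatography, so this trades selectivity for brevity. The fallback comes back to the route at 16.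

Step 7. The dioxirane may discriminate the faces poorly on an alkene that carries only small alkyl groups. The fallback replaces reagent control by chemical differentiation of the two epoxides and sets out from 12. Oxidation with mCPBA in CH2Cl2 gives 13 together with the syn epoxide F5. Warming the mixture with pyrrolidine and water consumes only F5, because its trans-diaxial opening occurs at the secondary C3'. This gives the amino alcohol F6, which is removed by an acid wash. Epoxide 13 could open diaxially only at the tertiary C4', so it is left untouched. This kinetic separation is known for the 1,2-oxides of limonene. The fallback comes back to the route at 13.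

Further compounds
F1 | step 4 | (E)-hydrazone of 6 with (R)-1-amino-2-(methoxymethyl)pyrrolidine | CC1(C)O[C@@](C)(C/C=N/N2CCC[C@@H]2COC)CC[C@@H]1Br
F2 | step 4 | (E)-RAMP hydrazone of F3, C1' configured as in 9 | CC1(C)O[C@@](C)([C@@H](/C=N/N2CCC[C@@H]2COC)CCC3(C)OCCO3)CC[C@@H]1Br
F3 | step 4 | (2S)-2-[(2R,5S)-5-bromo-2,6,6-trimethyloxan-2-yl]-4-(2-methyl-1,3-dioxolan-2-yl)butanal | CC1(C)O[C@@](C)([C@@H](C=O)CCC2(C)OCCO2)CC[C@@H]1Br
F4 | step 10 | (3S,6R)-3-bromo-6-[(1R,3S,4S)-3-bromo-4-chloro-4-methylcyclohexyl]-2,2,6-trimethyloxane | CC1(C)O[C@@](C)([C@@H]2CC[C@](C)(Cl)[C@@H](Br)C2)CC[C@@H]1Br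
F5 | step 7 | (1S,4R,6R)-4-[(2R,5S)-5-bromo-2,6,6-trimethyloxan-2-yl]-1-methyl-7-oxabicyclo[4.1.0]heptane | CC1(C)O[C@@](C)([C@@H]2CC[C@]3(C)O[C@@H]3C2)CC[C@@H]1Br
F6 | step 7 | (1S,2S,4R)-4-[(2R,5S)-5-bromo-2,6,6-trimethyloxan-2-yl]-1-methyl-2-(pyrrolidin-1-yl)cyclohexan-1-ol | CC1(C)O[C@@](C)([C@@H]2CC[C@](C)(O)[C@@H](N3CCCC3)C2)CC[C@@H]1Br
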